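**Retrosynthetic overview**

1. Numbering: ring carbons C1–C10 (C1=C2, C3 ketone, C4 carbinol, C5 and C6 crotonates, C7/C8 lactone fusion, C10 methine), C11–C13 the acrylate unit, C14 on C10, C15 on C4; β is the face of the C7–C11 bond. Last disconnection: the C4 tertiary alcohol, from the C4=C15 methylene ketone 23 by 1,4-hydrosilylation and Rubottom oxidation.
2. Key disconnection: the lactone O–C8 bond together with a transannular C3–C8 bond. The enabling feature is that the C3 carbonyl has only sp2 ring neighbours (C2 of C1=C2, and C4 carried as the C4=C15 methylene) and lies across the ring from C8, which is γ to the C12 carboxyl. Reconnecting C3–C8 folds the cyclodecadienone into a decalin-4a-ol (rings A and B) whose alkoxy radical can cut only the C3–C8 bond; the C8 radical is then captured oxidatively by the carboxylate.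
3. Decalin acid 22 comes from (R)-carvone, whose ring is ring A (C3 = carbonyl carbon, C4 bears the methyl, C7 bears the isopropenyl group, oxidized to the acrylate). C6–O is installed by vinylogous Rubottom oxidation and Mitsunobu inversion with crotonic acid; C5–O and C4=C15 by a Schenck ene reaction.
4. Ring B (C3, C2, C1, C10, C9, C8) is built by C8 alkylation with iodide 3 (source of C10), vinyl addition to C3 and ring-closing metathesis.
5. Ring order: ring A (carvone), ring B (metathesis), then in the key step the ring A/ring B fusion bond is cut to the ten-membered ring as the γ-lactone closes, then C4 hydroxylation.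

Key step: step 17

Assumption: (R)-carvone, (S)-3-bromo-2-methylpropan-1-ol, crotonic acid and crotonic anhydride are taken as commercial; the C3 carbinol of 15–22 is drawn as the epimer expected from axial attack, and either epimer serves because C3 becomes the ketone in step 17.

**Route**

Step 1
Reactants: 1 (S)-3-bromo-2-methylpropan-1-ol
Product: 2 (S)-(3-bromo-2-methylpropoxy)(tert-butyl)dimethylsilane
Conditions: TBSCl, imidazole, CH2Cl2, 0 °C to rt
Reagents that add atoms: tert-butyldimethylsilyl chloride, CC(C)(C)[Si](C)(C)Cl
Why: Routine silyl ether formation protects the primary alcohol and leaves the stereocentre (the future C10) untouched.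

Step 2
Reactants: 2 (S)-(3-bromo-2-methylpropoxy)(tert-butyl)dimethylsilane
Product: 3 (S)-tert-butyl(3-iodo-2-methylpropoxy)dimethylsilane
Conditions: NaI, acetone, reflux
Reagents that add atoms: sodium iodide, [Na+].[I-]
Why: Finkelstein exchange (SN2 at the CH2 carbon) gives the more reactive iodide without touching the neighbouring stereocentre.

Step 3
Reactants: 4 (R)-carvone
Product: 5 (R)-10-hydroxycarvone
Conditions: SeO2 (cat.), t-BuOOH, CH2Cl2, rt
Reagents that add atoms: tert-butyl hydroperoxide, CC(C)(C)OO
Why: Riley-type allylic oxidation (ene reaction then 2,3-sigmatropic shift) hydroxylates the methyl group of the electron-rich isopropenyl alkene, the enone alkene being too electron-poor to react.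

Step 4
Reactants: 5 (R)-10-hydroxycarvone
Product: 6 TBDPS ether of 10-hydroxycarvone
Conditions: TBDPSCl, imidazole, CH2Cl2, rt
Reagents that add atoms: tert-butyl(chloro)diphenylsilane, CC(C)(C)[Si](Cl)(c1ccccc1)c1ccccc1
Why: Silylation of the primary allylic alcohol gives a robust ether that survives the enolate, organometallic and oxidation steps up to step 15.

Step 5
Reactants: 6 TBDPS ether of 10-hydroxycarvone; 3 (S)-tert-butyl(3-iodo-2-methylpropoxy)dimethylsilane
Product: 8 trans-8-alkylated enone, via lithium enolate 7 (not isolated)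
Conditions: LiN(iPr)2, THF, −78 °C; then 3, DMPU, −78 to −20 °C
Reagents that add atoms: none
Why: Kinetic α′-deprotonation and SN2 alkylation of the cross-conjugated lithium enolate (ketone enolate alkylation) occur anti to the adjacent C7 substituent, setting C8 trans to C7, while C10 is carried in unchanged from 3.

Step 6
Reactants: 8 trans-8-alkylated enone
Product: 10 6α-hydroxy enone, via silyl dienol ether 9 (not isolated)
Conditions: TMSOTf, Et3N, CH2Cl2, 0 °C; then dimethyldioxirane, acetone, −78 °C; aq. NaHCO3 work-up
Reagents that add atoms: dimethyldioxirane, CC1(C)OO1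
Why: Soft enolization away from the hindered tertiary C8 gives the linear dienol ether, whose terminal C5=C6 bond is epoxidized anti to the pseudoaxial C7 substituent and collapses to the γ-hydroxy enone (vinylogous Rubottom oxidation), so the new C6 hydroxyl is α, trans to the C7 side chain.

Step 7
Reactants: 10 6α-hydroxy enone
Product: 11 6β-crotonate enone
Conditions: (E)-crotonic acid, PPh3, DIAD, THF, 0 °C
Reagents that add atoms: (E)-crotonic acid, C/C=C/C(=O)O
Why: Mitsunobu esterification inverts the activated allylic C6 carbinol by SN2, so the first crotonate is installed with the required 6β configuration (cis to the C7 side chain).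

Step 8
Reactants: 11 6β-crotonate enone
Product: 12 primary alcohol at C1
Conditions: HF·pyridine, pyridine, THF, 0 °C
Reagents that add atoms: none
Why: Acidic fluoride removes the unhindered primary alkyl TBS ether much faster than the TBDPS ether (selective desilylation), and the enone and crotonate are inert.

Step 9
Reactants: 12 primary alcohol at C1
Product: 13 C1 aldehyde
Conditions: Dess–Martin periodinane, NaHCO3, CH2Cl2, 0 °C to rt
Reagents that add atoms: none
Why: Buffered Dess–Martin oxidation gives the aldehyde under non-basic conditions that do not epimerize the adjacent C10 stereocentre.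

Step 10
Reactants: 13 C1 aldehyde
Product: 14 terminal alkene (vinyl group on C10)
Conditions: Ph3PCH3Br, KN(SiMe3)2, THF, −78 to 0 °C
Reagents that add atoms: methyltriphenylphosphonium bromide, C[P+](c1ccccc1)(c1ccccc1)c1ccccc1.[Br-]
Why: Wittig methylenation is far faster at the aldehyde than at the hindered conjugated ketone and at low temperature outruns epimerization of C10.

Step 11
Reactants: 14 terminal alkene (vinyl group on C10)
Product: 15 divinyl carbinol (3β-hydroxy 3α-vinyl)
Conditions: CH2=CHMgBr, CeCl3, THF, −78 °C
Reagents that add atoms: vinylmagnesium bromide, C=C[Mg]Br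
Why: The organocerium reagent adds 1,2 to the enone carbonyl without touching the crotonate (CeCl3-mediated Grignard addition), axial attack being expected to give the 3β-alcohol drawn, a stereocentre that is erased in step 17.

Step 12
Reactants: 15 divinyl carbinol (3β-hydroxy 3α-vinyl)
Product: 16 cis-fused decalinol (rings A and B)
Conditions: second-generation Grubbs catalyst (cat.), CH2Cl2, 40 °C
Reagents that add atoms: none
Why: Ring-closing metathesis joins the two monosubstituted vinyl groups into the cyclohexene of ring B (C1=C2, necessarily Z), the 1,1-disubstituted, trisubstituted and conjugated alkenes reacting far more slowly.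

Step 13
Reactants: 16 cis-fused decalinol (rings A and B)
Product: 18 5α-alcohol with C4=C15 methylene, via allylic hydroperoxide 17 (not isolated)
Conditions: O2, tetraphenylporphyrin (cat.), visible light, CH2Cl2, 0 °C; then PPh3
Reagents that add atoms: oxygen, O=O
Why: In this Schenck ene reaction singlet oxygen attacks the only trisubstituted alkene, can abstract hydrogen only from C15 (C3 has none and H6 is geminal to the ester and lies in the alkene plane) and bonds to C5 anti to the axial 6β-crotonate, so phosphine reduction gives the 5α-alcohol together with the C4=C15 methylene.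

Step 14
Reactants: 18 5α-alcohol with C4=C15 methylene
Product: 19 5α,6β-bis-crotonate
Conditions: (E)-crotonic anhydride, DMAP, Et3N, CH2Cl2, 0 °C to rt
Reagents that add atoms: (E)-crotonic anhydride, C/C=C/C(=O)OC(=O)/C=C/C
Why: DMAP-catalysed acylation esterifies the secondary allylic alcohol while the hindered tertiary C3 hydroxyl stays free.

Step 15
Reactants: 19 5α,6β-bis-crotonate
Product: 20 primary allylic alcohol at C12
Conditions: Bu4NF, AcOH, THF, 0 °C to rt
Reagents that add atoms: none
Why: Fluoride cleaves the silyl ether, and the acetic acid buffer keeps the medium mild enough for the crotonates and the tertiary bis-allylic alcohol.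

Step 16
Reactants: 20 primary allylic alcohol at C12
Product: 22 decalinol acrylic acid, via enal 21 (not isolated)
Conditions: TEMPO (cat.), PhI(OAc)2, CH2Cl2, rt; then NaClO2, NaH2PO4, 2-methyl-2-butene, t-BuOH/H2O, 0 °C
Reagents that add atoms: sodium chlorite, [Na+].[O-]Cl=O
Why: Oxoammonium oxidation is selective for the primary allylic alcohol and the Pinnick oxidation then converts the enal into the acrylic acid at near-neutral pH, conditions under which the tertiary bis-allylic alcohol and the esters survive.

Step 17
Reactants: 22 decalinol acrylic acid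
Product: 23 ten-membered keto lactone (trans-fused 12,8-olide)
Conditions: Pb(OAc)4, Cu(OAc)2, CaCO3, PhH, 70 °C
Reagents that add atoms: none
Why: Proposed new method: ligand exchange gives the C3 alkoxide of tetravalent lead, homolysis frees the C3 alkoxy radical, and β-scission of the C3–C8 ring-fusion bond unveils the C3 ketone (already flanked by C1=C2 and C4=C15) inside the ten-membered ring and leaves a secondary radical at C8, which is captured by the divalent copper held on the C12 carboxylate and collapses through an organocopper intermediate of trivalent copper to the C8–O bond. The closest known reaction types are the Pb(OAc)4 β-fragmentation of ring-fusion tertiary carbinols to medium-ring enones and the copper-mediated oxidative lactonization of γ-carboxyalkyl radicals in Mn(OAc)3/Cu(OAc)2 lactone annulations; their union on a bis-allylic decalinol acid is not known. The five-membered lactone closes in a 5-exo sense at C8 (C–O reductive elimination from a six-membered copper chelate), whereas the ten-membered ring is not closed but released by the cut. C8 is set by least-motion capture: in ring A the C9 and C11 substituents are trans-diequatorial, so the carboxylate on C11 reaches only the lobe of the C8 radical opposite the departing C3, which maps onto the trans-fused lactone, also the less strained fusion on the cyclodecadienone. The scission is regioselective because the other two bonds at C3 would give vinyl radicals (C2 and C4 are sp2), and the Z geometry of C1=C2 is inherited from the cyclohexene of ring B. The step needs radical capture to outrun transannular 6-endo addition of C8 to the C15 methylene, which the copper bound to the γ-carboxylate (intramolecular capture) and a base free of nucleophilic amines are meant to secure.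

Step 18
Reactants: 23 ten-membered keto lactone (trans-fused 12,8-olide)
Product: 24 triethylsilyl dienol ether
Conditions: RhCl(PPh3)3 (cat.), Et3SiH, PhH, rt
Reagents that add atoms: triethylsilane, CC[SiH](CC)CC
Why: Rhodium-catalysed 1,4-hydrosilylation takes place at the terminal s-cis methylene ketone (conjugated esters and the α-methylene lactone need heating), delivering hydrogen to C15 and giving the silyl enol ether C3=C4 without a metal enolate that could expel the C5 crotonate.

Step 19
Reactants: 24 triethylsilyl dienol ether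
Product: 26 target CNP0223772.1, via silyloxy ketone 25 (not isolated)
Conditions: dimethyldioxirane, acetone/CH2Cl2, −78 to 0 °C; then HF·pyridine, THF, 0 °C
Reagents that add atoms: dimethyldioxirane, CC1(C)OO1
Why: In this Rubottom oxidation the electron-rich enol ether is epoxidized on the face anti to the C5–C6 ring bond with H5 eclipsing the enol ether plane (A(1,3) strain), which places the new C4 oxygen β and trans to the C5 crotonate, and fluoride then frees the tertiary alcohol.

**Compound list**

1 | (S)-3-bromo-2-methylpropan-1-ol | BrC[C@@H](C)CO | starting material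
2 | (S)-(3-bromo-2-methylpropoxy)(tert-butyl)dimethylsilane | BrC[C@@H](C)CO[Si](C)(C)C(C)(C)C | intermediate
3 | (S)-tert-butyl(3-iodo-2-methylpropoxy)dimethylsilane | IC[C@@H](C)CO[Si](C)(C)C(C)(C)C | intermediate
4 | (R)-carvone, (R)-2-methyl-5-(prop-1-en-2-yl)cyclohex-2-en-1-one | C=C(C)[C@@H]1CC=C(C)C(=O)C1 | starting material
5 | (R)-10-hydroxycarvone, (R)-5-(3-hydroxyprop-1-en-2-yl)-2-methylcyclohex-2-en-1-one | C=C(CO)[C@@H]1CC=C(C)C(=O)C1 | intermediate
6 | tert-butyldiphenylsilyl ether of 5 | C=C(CO[Si](c2ccccc2)(c3ccccc3)C(C)(C)C)[C@@H]1CC=C(C)C(=O)C1 | intermediate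
7 | lithium enolate of 6 (C3–OLi, C3=C8) | C=C(CO[Si](c2ccccc2)(c3ccccc3)C(C)(C)C)[C@@H]1CC=C(C)C(O[Li])=C1 | intermediate (not isolated)
8 | enone 6 carrying at C8 the (R)-3-(tert-butyldimethylsilyloxy)-2-methylpropyl chain, trans to the C7 side chain | C=C(CO[Si](c2ccccc2)(c3ccccc3)C(C)(C)C)[C@@H]1CC=C(C)C(=O)[C@H]1C[C@@H](C)CO[Si](C)(C)C(C)(C)C | intermediate
9 | linear trimethylsilyl dienol ether of 8 (C3–OSiMe3, C3=C4, C5=C6) | C=C(CO[Si](c2ccccc2)(c3ccccc3)C(C)(C)C)[C@@H]1C=CC(C)=C(O[Si](C)(C)C)[C@H]1C[C@@H](C)CO[Si](C)(C)C(C)(C)C | intermediate (not isolated)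
10 | 6α-hydroxy enone (hydroxyl trans to the C7 side chain) | C=C(CO[Si](c2ccccc2)(c3ccccc3)C(C)(C)C)[C@@H]1[C@@H](O)C=C(C)C(=O)[C@H]1C[C@@H](C)CO[Si](C)(C)C(C)(C)C | intermediate
11 | 6β-(E)-crotonate enone (ester cis to the C7 side chain) | C=C(CO[Si](c2ccccc2)(c3ccccc3)C(C)(C)C)[C@@H]1[C@H](OC(=O)/C=C/C)C=C(C)C(=O)[C@H]1C[C@@H](C)CO[Si](C)(C)C(C)(C)C | intermediate
12 | primary alcohol (C1–OH) from 11 | C=C(CO[Si](c2ccccc2)(c3ccccc3)C(C)(C)C)[C@@H]1[C@H](OC(=O)/C=C/C)C=C(C)C(=O)[C@H]1C[C@@H](C)CO | intermediate
13 | aldehyde (C1 = CHO) | C=C(CO[Si](c2ccccc2)(c3ccccc3)C(C)(C)C)[C@@H]1[C@H](OC(=O)/C=C/C)C=C(C)C(=O)[C@H]1C[C@@H](C)C=O | intermediate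
14 | terminal alkene (C8 chain = (R)-2-methylbut-3-enyl) | C=C(CO[Si](c2ccccc2)(c3ccccc3)C(C)(C)C)[C@@H]1[C@H](OC(=O)/C=C/C)C=C(C)C(=O)[C@H]1C[C@@H](C)C=C | intermediate
15 | tertiary divinyl carbinol (3β-OH, 3α-vinyl) | C=C(CO[Si](c2ccccc2)(c3ccccc3)C(C)(C)C)[C@@H]1[C@H](OC(=O)/C=C/C)C=C(C)[C@@](O)(C=C)[C@H]1C[C@@H](C)C=C | intermediate
16 | cis-fused decalinol: 3β-OH, 8β-H, 10β-CH3, C1=C2 and C4=C5, 6β-crotonate, C7 side chain CH2=C(CH2OTBDPS) | C=C(CO[Si](c3ccccc3)(c4ccccc4)C(C)(C)C)[C@@H]1[C@H](OC(=O)/C=C/C)C=C(C)[C@@]2(O)C=C[C@H](C)C[C@@H]12 | intermediate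
17 | 5α-hydroperoxide with C4=C15 methylene | C=C(CO[Si](c3ccccc3)(c4ccccc4)C(C)(C)C)[C@@H]1[C@H](OC(=O)/C=C/C)[C@@H](OO)C(=C)[C@@]2(O)C=C[C@H](C)C[C@@H]12 | intermediate (not isolated)
18 | 5α-alcohol with C4=C15 methylene | C=C(CO[Si](c3ccccc3)(c4ccccc4)C(C)(C)C)[C@@H]1[C@H](OC(=O)/C=C/C)[C@@H](O)C(=C)[C@@]2(O)C=C[C@H](C)C[C@@H]12 | intermediate
19 | 5α,6β-bis-(E)-crotonate | C=C(CO[Si](c3ccccc3)(c4ccccc4)C(C)(C)C)[C@@H]1[C@H](OC(=O)/C=C/C)[C@@H](OC(=O)/C=C/C)C(=C)[C@@]2(O)C=C[C@H](C)C[C@@H]12 | intermediate
20 | primary allylic alcohol (C12–OH) | C=C(CO)[C@@H]1[C@H](OC(=O)/C=C/C)[C@@H](OC(=O)/C=C/C)C(=C)[C@@]2(O)C=C[C@H](C)C[C@@H]12 | intermediate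
21 | enal (C12 = CHO) | C=C(C=O)[C@@H]1[C@H](OC(=O)/C=C/C)[C@@H](OC(=O)/C=C/C)C(=C)[C@@]2(O)C=C[C@H](C)C[C@@H]12 | intermediate (not isolated)
22 | decalinol acrylic acid (key-step precursor) | C=C(C(=O)O)[C@@H]1[C@H](OC(=O)/C=C/C)[C@@H](OC(=O)/C=C/C)C(=C)[C@@]2(O)C=C[C@H](C)C[C@@H]12 | intermediate
23 | ten-membered lactone: (1Z)-en-3-one, C4=C15 methylene, 5α,6β-bis-crotonate, trans-fused 12,8-olide, 10β-CH3 | C=C1C(=O)O[C@@H]2C[C@@H](C)/C=C\C(=O)C(=C)[C@H](OC(=O)/C=C/C)[C@@H](OC(=O)/C=C/C)[C@@H]12 | intermediate
24 | triethylsilyl dienol ether of 23 (C3–OSiEt3, C3=C4, C15 = CH3) | C=C1C(=O)O[C@@H]2C[C@@H](C)/C=C\C(O[Si](CC)(CC)CC)=C(C)/[C@H](OC(=O)/C=C/C)[C@@H](OC(=O)/C=C/C)[C@@H]12 | intermediate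
25 | 4β-triethylsilyloxy ketone | C=C1C(=O)O[C@@H]2C[C@@H](C)/C=C\C(=O)[C@@](C)(O[Si](CC)(CC)CC)[C@H](OC(=O)/C=C/C)[C@@H](OC(=O)/C=C/C)[C@@H]12 | intermediate (not isolated)
26 | CNP0223772.1 | C=C1C(=O)O[C@@H]2C[C@@H](C)/C=C\C(=O)[C@@](C)(O)[C@H](OC(=O)/C=C/C)[C@@H](OC(=O)/C=C/C)[C@@H]12 | target

**Step count and risks**

Total: 19 steps (2 for iodide 3, 17 from (R)-carvone). Longest linear sequence: 17 steps (steps 3 to 19).

Steps most likely to fail:

Step 17. Oxidative capture of the C8 radical may be outrun by transannular addition to the C15 methylene or by hydrogen loss to an alkene, and the lactone fusion may form with poor control. The fallback sets out from acid 22 and uses known chemistry. Esterification with O-tert-butyl-N,N′-diisopropylisourea gives the tert-butyl ester F1. Hypoiodite fragmentation (PhI(OAc)2, I2, visible light, CH2Cl2) cuts the same C3–C8 bond but traps the C8 radical by iodine-atom transfer, which is faster than any cyclization, giving the ring-expanded C8 iodide F2 as a ten-membered dienone (C8 epimers). AgOTf with 2,6-di-tert-butylpyridine then ionizes the iodide, the ester carbonyl oxygen closes the lactone and isobutene is lost. The route is rejoined at lactone 23; the trans fusion is expected as the less strained outcome of the cation-type closure and a cis isomer would be separated.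

Step 18. The hydrosilylation may fail to distinguish the C4=C15 methylene ketone from the α-methylene lactone, or rhodium may ionize the allylic C5 crotonate. The fallback sets out from lactone 23. Weitz–Scheffer epoxidation with t-BuOOLi (THF, −78 °C), which selects the most electrophilic terminal enone, gives the spiro-epoxide F3. MgI2 opens it at the primary carbon C15 (C4 is quaternary) to the iodohydrin F4. Radical deiodination with (Me3Si)3SiH and AIBN turns C15 into the methyl group and comes back at target 26, by-passing 24 and 25.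

Step 13. Delivery of oxygen to C5 may show poor facial selectivity. The ene reaction is kept for its regiochemistry and the C5 epimers are made to converge. Setting out from decalinol 16, ene reaction and phosphine reduction are run as before; the 5β-alcohol F5 is separated and esterified with crotonic acid under Mitsunobu conditions (PPh3, DIAD), which inverts C5, while the 5α-alcohol 18 is acylated as in step 14. Both streams come back at bis-crotonate 19.

Further compounds
F1 | step 17 | tert-butyl ester of acid 22 | C=C(C(=O)OC(C)(C)C)[C@@H]1[C@H](OC(=O)/C=C/C)[C@@H](OC(=O)/C=C/C)C(=C)[C@@]2(O)C=C[C@H](C)C[C@@H]12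
F2 | step 17 | ring-expanded C8 iodide, ten-membered (1Z)-dienone tert-butyl ester (C8 epimers) | C=C(C(=O)OC(C)(C)C)[C@@H]1[C@H](OC(=O)/C=C/C)[C@@H](OC(=O)/C=C/C)C(=C)C(=O)/C=C\[C@H](C)CC1I
F3 | step 18 | C4,C15 spiro-epoxide of lactone 23 (epoxide oxygen β at C4) | C=C1C(=O)O[C@@H]2C[C@@H](C)/C=C\C(=O)[C@]3(CO3)[C@H](OC(=O)/C=C/C)[C@@H](OC(=O)/C=C/C)[C@@H]12
F4 | step 18 | 4β-hydroxy 15-iodide (iodohydrin) | C=C1C(=O)O[C@@H]2C[C@@H](C)/C=C\C(=O)[C@@](CI)(O)[C@H](OC(=O)/C=C/C)[C@@H](OC(=O)/C=C/C)[C@@H]12
F5 | step 13 | 5β-alcohol, C5 epimer of 18 | C=C(CO[Si](c3ccccc3)(c4ccccc4)C(C)(C)C)[C@@H]1[C@H](OC(=O)/C=C/C)[C@H](O)C(=C)[C@@]2(O)C=C[C@H](C)C[C@@H]12
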